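# Total synthesis proposal for CNP0260503.1 (3β,12α,13-trihydroxy C19-gibberellin 19,10-lactone)

## Analysis of the target

- **Ring system.** The target is a pentacyclic C19 gibberellin. It has a 6-5-6-5 carbocycle (rings A–D). A γ-lactone (C19) spans C4 and C10 across the α face of ring A. Rings C and D form a bicyclo[3.2.1]octane.
- **Stereocentres.** Nine stereocentres (C3, C4, C5, C6, C8, C9, C10, C12, C13) form one unbroken array. Four of them (C4, C8, C10, C13) are fully substituted.
- **Ring fusions.** A/B is trans (10α-O, 5β-H). B/C is cis (9β-H and C15 both β). The 6β-carboxyl is trans to C4.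
- **Hydroxyl groups.** The 3β-OH is cis to the C18 methyl and anti to C19. The 12α-OH is axial on ring C, on the face away from the C15–C16 bridge.
- **Sensitive groups.**
  - The β-hydroxy lactone epimerises at C3 in base by retro-aldol.
  - The 13-hydroxy-16-ene undergoes Wagner–Meerwein rearrangement in strong acid.
  - In any intermediate where a C8 or C13 carbonyl acidifies C9–H, the C10 carboxylate can be lost by elimination.
- **Difficulty.** Quaternary C8 must be built next to the C6 ester. 5β-H must be placed on the more hindered face of ring A. The 12,13-diol must end up beside an exocyclic alkene.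
- **Feature carrying the strategy.** Bridgehead C13 is a tertiary allylic alcohol bonded directly to the methylene-bearing C16 of five-membered ring D. This is what remains when a C13 ketyl radical takes over a vinyl group from its neighbour C14.

## Retrosynthetic reasoning

**Deprotection (26 ⇒ 25 ⇒ 24).** The free acid and the three hydroxyls are unmasked last. The C7 methyl ester is cleaved by SN2 attack of a thiolate on the methyl group while O3 and O12 are still silylated. No C3 alkoxide can then trigger retro-aldol. Buffered fluoride removes both silyl ethers afterwards and spares the 13-hydroxy-16-ene.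

**C13–C16 (24 ⇒ 23).** Moving C16 back from C13 to C14 turns ring D into a methylenecyclobutane (C8–C15–C16–C14) next to a C13 ketone. The forward reaction is a ketyl 1,2-vinyl shift. It delivers the bridgehead alcohol, the exocyclic methylene and the C14 one-carbon bridge at their final oxidation levels. It is paid for by cyclobutane strain. No other cut of ring D gives all three features from one functional group.

**C12–O (23 ⇒ 22 ⇒ 21).** O12 sits α to the C13 ketone, so it is an enolate oxidation. It is placed after the cycloaddition. In 21 the ketone α-CH2 is the kinetically most accessible acidic site. In enone 19 the most acidic proton is C6–H, and a C9 carbanion would expel the lactone.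

**C8–C15 and C14–C16 (21 ⇒ 19 + 20).** The four-membered ring is the head-to-head photoadduct of 20 with the C8=C14 enone of 19. This sets quaternary C8. C14 is only a relay centre.

**C6–C8 and the lactone C–O bond (19 ⇒ 16).**
- The enone is read as a 1,3-transposed vinylogous ester. The C7 ester enolate attacks the C8 carbonyl, and acid then moves the carbonyl to C13.
- Closing ring B fixes C7 on the β face. The freed 10α-OH can then acylate only on C19, with which it is locked syn-diaxial.
- Forming the lactone earlier would let the flexible C7 ester capture O10. It would also put a good leaving group β to C9 during the base step.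

**C9–C10 (16 ⇒ 13 + 14).** C9 is the α′ carbon of 14 and C10 is a ring-A ketone. An aldol addition makes the bond and the tertiary C10–O in one operation. Silylation of the aldolate freezes it.

**C10 ketone and 5β-H (13 ⇒ 12 ⇒ 11 ⇒ 10).** External reagents approach ring A from the α face, but H5 must be β. The hydrogen is therefore delivered from within. An α-epoxide of the C5=C10 alkene rearranges by a C10→C5 hydride shift on the β face. The alkene comes from deconjugating enoate 10.

**Excision of one carbon (10 ⇒ 9 ⇒ 8 ⇒ 7).** C19, C7 and C6 are all ring atoms of the second ring of dienone 7. Cleaving its disubstituted enone bond, with loss of the α-carbon, turns that ring into the C19 and C7 carboxyl groups. The Z-alkene geometry is inherited from the ring.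

**C3 and C4 (7 ⇒ 6 ⇒ 5 ⇒ 4 ⇒ 3 ⇒ 1 + 2).** Ring A is 1. Michael addition to 2 gives prochiral triketone 3. A catalytic enamine aldol picks one of its two enantiotopic ring carbonyls (C4). Hydride delivery anti to the angular methyl then sets C3.

## Alternatives that were turned down

**Alternative 1:**
- *Disconnection:* C8–C9 and C11–C12, opening rings B and C to a chain.
- *Forward key step:* An intramolecular Diels–Alder reaction. A C9–C11 vinyl ketone adds to a 12,13-dioxygenated C8–C14–C13–C12 diene held by a C6–C5–C10 tether, giving hydrindanone A1.
- *In favour:* Two rings and three stereocentres (C8, C9, C12) arise at once. The propargyl arm of A1 allows a ketyl–alkyne closure of ring D. That closure is as well founded as the vinyl shift and needs no photochemistry, so on this point it is equally strong.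
- *Against:*
  - The diene terminus C8 is fully substituted.
  - The geometry of a doubly oxygenated diene must be controlled, and the vinyl ketone is prone to polymerise.
  - Nothing in the chain fixes the absolute sense, so a chiral catalyst or auxiliary is needed.
  - A1 carries neither C7 nor ring A, quaternary C4 or the lactone. All of these would be added one after another at C10, C5 and C6.
  - The 12-ether α to the later C13 ketyl poses the same elimination problem.
- *Comparison:* The chosen route starts with C3, C4, C6, C7 and C19 already present in one cheap enantiopure bicycle. It spends only two steps on ring D.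

**Alternative 2:**
- *Disconnection:* C5–C10 and C3–C4, opening rings A and B.
- *Forward key step:* An intramolecular furan Diels–Alder reaction. A furan on C9 adds across a Z-enoate C4=C5 to give the oxygen-bridged pentacycle A2.
- *In favour:* Rings A and B, quaternary C4 and both C3–O and C10–O appear in one step. In bond count per step it is stronger than anything in the chosen route.
- *Against:*
  - Furan cycloadditions are reversible, and this one must create a quaternary centre from a trisubstituted dienophile.
  - The whole C/D bicyclooctane with its protected diol has to be built first and carried through.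
  - The single bridging oxygen of A2 holds C3 and C10 on the same (α) face, whereas the target has 10α-O but 3β-OH. After ether cleavage C3 must be inverted, the C1=C2 alkene reduced and the lactone formed separately.
- *Comparison:* The chosen route sets 3β-O directly in its third step. The risky cyclisation is left for a late, strain-driven and irreversible step.

**Alternative 3:**
- *Disconnection:* C9–C10, opening ring B to a prochiral 4,4-disubstituted cyclohexadienone carrying a C10 aldehyde.
- *Forward key step:* A carbene-catalysed intramolecular Stetter reaction. It adds the acyl anion to one of two enantiotopic β-carbons and gives hydrindenedione A3.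
- *In favour:* Catalytic asymmetric desymmetrisation of this substrate class is well established. C8 and C9 are set together, and A3 is reached in very few steps. As an entry to the B/C core it is shorter than the chosen route.
- *Against:*
  - The surviving enone carbonyl of A3 is at C12. A 1,2-transposition with oxidation is needed for the 12-ol/13-one pattern.
  - C5 and C6 are bare methylenes. C7, ring A, C4, C3 and the lactone all remain to be built.
  - Ring D still has to be closed.
- *Comparison:* The early brevity is lost afterwards. The chosen strategy also relies on a catalytic desymmetrisation, but of the ring that carries the hardest quaternary carbon and the lactone carbonyl.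

Key step: step 17

Remark on the chemistry: locants are gibberellane locants throughout (C18 = methyl, C19 = lactone carbonyl, C7 = carboxyl carbon). α is the face of ring A that carries the lactone bridge, and β is the opposite face.

## Route

Step 1
Reactants: 1 2-methylcyclohexane-1,3-dione; 2 methyl vinyl ketone
Product: 3 2-methyl-2-(3-oxobutyl)cyclohexane-1,3-dione
Conditions: AcOH (cat.), hydroquinone (cat.), H2O, 70 °C
Reagents that add atoms: none
Why: Michael addition of the acidic 1,3-dione to the enone; the new quaternary carbon (C4) is still prochiral.

Step 2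
Reactants: 3 2-methyl-2-(3-oxobutyl)cyclohexane-1,3-dione
Product: 4 (S)-Wieland–Miescher ketone, (8aS)-8a-methyl-3,4,8,8a-tetrahydronaphthalene-1,6(2H,7H)-dione
Conditions: L-proline (cat.), DMSO, rt; recrystallisation
Reagents that add atoms: none
Why: Hajos–Parrish–Eder–Sauer–Wiechert aldol condensation; the proline enamine of the side-chain ketone attacks one of the two enantiotopic ring carbonyls and so fixes C4, and crystallisation should raise the enantiopurity.

Step 3
Reactants: 4 (S)-Wieland–Miescher ketone
Product: 5 (4aS,5S)-5-hydroxy-4a-methyl-4,4a,5,6,7,8-hexahydronaphthalen-2(3H)-one (3β-OH, cis to the angular methyl)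
Conditions: NaBH4, EtOH, 0 °C
Reagents that add atoms: none
Why: The saturated ketone is more electrophilic than the enone; hydride arrives anti to the axial angular methyl, so the hydroxyl ends cis to C18, which is the 3β configuration.

Step 4
Reactants: 5 hydroxy enone
Product: 6 (4aS,5S)-5-(tert-butyldimethylsilyloxy)-4a-methyl-4,4a,5,6,7,8-hexahydronaphthalen-2(3H)-one
Conditions: TBSCl, imidazole, DMF, rt → 40 °C
Reagents that add atoms: tert-butyldimethylsilyl chloride, CC(C)(C)[Si](C)(C)Cl
Why: Standard silylation; the hindered secondary TBS ether should survive every later acidic and basic step up to the final fluoride treatment.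

Step 5
Reactants: 6 silyloxy enone
Product: 7 (4aS,5S)-5-(tert-butyldimethylsilyloxy)-4a-methyl-5,6,7,8-tetrahydronaphthalen-2(4aH)-one (cross-conjugated dienone)
Conditions: DDQ, dioxane, reflux
Reagents that add atoms: none
Why: Quinone dehydrogenation of a 4-en-3-one type enone under neutral conditions proceeds through the cross-conjugated dienol and introduces the disubstituted α′,β′ double bond (future C19 and the carbon to be excised).

Step 6
Reactants: 7 cross-conjugated dienone
Product: 8 ring-A aldehyde acid: cyclohexane with a (Z)-CH–CO2H alkylidene at C5 (C7 syn to C4), 4α-CHO, 4β-CH3, 3β-OTBS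
Conditions: OsO4 (cat.), NaIO4, dioxane–H2O, rt
Reagents that add atoms: sodium periodate, [Na+].[O-]I(=O)(=O)=O; water, O
Why: Lemieux–Johnson cleavage; osmylation should prefer the less hindered disubstituted enone bond over the β,β-disubstituted one, as in ring-A cleavage of steroidal 1,4-dien-3-ones. Periodate then cleaves the glycol and the resulting α-keto aldehyde, so one carbon leaves as formic acid; 8 may rest as its six-membered lactol.

Step 7
Reactants: 8 ring-A aldehyde acid
Product: 9 ring-A diacid: (Z)-CH–CO2H alkylidene at C5, 4α-CO2H, 4β-CH3, 3β-OTBS
Conditions: NaClO2, NaH2PO4, 2-methyl-2-butene, t-BuOH–H2O, rt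
Reagents that add atoms: sodium chlorite, [Na+].[O-]Cl=O
Why: Pinnick oxidation of the non-enolisable neopentyl aldehyde (through the open form of the lactol); the enoic acid and the silyl ether are inert.

Step 8
Reactants: 9 ring-A diacid
Product: 10 ring-A dimethyl ester: (Z)-CH–CO2Me alkylidene at C5, 4α-CO2Me, 4β-CH3, 3β-OTBS
Conditions: MeI, K2CO3, DMF, rt
Reagents that add atoms: iodomethane, CI
Why: Carboxylate alkylation is an SN2 reaction at methyl, so the hindrance around C19 does not matter.

Step 9
Reactants: 10 ring-A dimethyl ester
Product: 11 β,γ-unsaturated diester: C5=C10 cyclohexene bearing CH2CO2Me on C5, 4α-CO2Me, 4β-CH3, 3β-OTBS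
Conditions: LDA, DMPU, THF, −78 °C; AcOH, −78 °C
Reagents that add atoms: none
Why: Deconjugative protonation; C10 carries the only γ-hydrogens, and the dienolate is protonated kinetically at the α-carbon C6. Relief of the allylic strain between the Z-ester and quaternary C4 also favours 11 thermodynamically.

Step 10
Reactants: 11 β,γ-unsaturated diester
Product: 12 5α,10α-epoxide of 11
Conditions: m-CPBA, CH2Cl2, 0 °C
Reagents that add atoms: 3-chloroperoxybenzoic acid, O=C(OO)c1cccc(Cl)c1
Why: Prilezhaev epoxidation of the only alkene; in the half-chair with equatorial OTBS the allylic 4β-methyl is pseudo-axial, so both β substituents screen the β face and the peracid should add from the α face.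

Step 11
Reactants: 12 5α,10α-epoxide
Product: 13 keto diester: C10 ketone, 5β-H with α-CH2CO2Me, 4α-CO2Me, 4β-CH3, 3β-OTBS
Conditions: BF3·OEt2 (cat.), CH2Cl2, −78 → −20 °C
Reagents that add atoms: none
Why: Meinwald rearrangement; the Lewis acid opens the epoxide at tertiary C5, and the C10 hydrogen, which lies on the β face anti to the departing oxygen, migrates to C5. The attack face of step 10 is thereby inverted into 5β-H, as in the 5α,6α-epoxide → 5β-6-ketone rearrangement of steroids; C5 is used before it can epimerise.

Step 12
Reactants: 13 keto diester; 14 3-ethoxycyclohex-2-en-1-one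
Product: 16 C10 trimethylsilyl ether of the C9–C10 aldol adduct (10α-OTMS 9β-H), via lithium aldolate 15 (not isolated)
Conditions: LDA, 14, THF, −78 °C; 13; then TMSCl, −78 → −20 °C
Reagents that add atoms: chlorotrimethylsilane, C[Si](C)(C)Cl
Why: Kinetic α′-enolate of the vinylogous ester in an aldol addition. The axial 4α-ester blocks axial attack, so the bulky enolate enters equatorially from the β side and O10 ends α. The ring-locked E-enolate in a closed transition state with the C5 branch equatorial gives the anti adduct, which is 9β-H. Silylation stops retro-aldol and stops acylation of O10 by the flexible C7 ester.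

Step 13
Reactants: 16 silylated aldol adduct
Product: 19 A/B/C lactone enone (13-oxo-8(14)-ene 19→10-lactone 7-methyl ester 3β-OTBS), via lithium C8-alkoxide 17 (not isolated), via hydroxy enone diester 18 (not isolated)
Conditions: LDA, THF, −78 → −30 °C; then 1 M HCl, THF, 0 °C → rt
Reagents that add atoms: water, O
Why: Intramolecular Stork–Danheiser sequence; the accessible C6 methylene is deprotonated faster than tertiary C9–H, and the ester enolate closes ring B (5-exo-trig) on the C8 carbonyl. Acid ionises the allylic carbinol, transposes the carbonyl to C13 and removes the TMS group; the 10α-OH, now locked syn-diaxial to the 4α-ester, lactonises. C6–H is vinylogously acidic and settles as the 6β-ester, trans to C4.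

Step 14
Reactants: 19 A/B/C lactone enone; 20 propadiene (allene)
Product: 21 head-to-head photoadduct: methylenecyclobutane C8–C15–C16–C14 cis-fused on the β face, C13 ketone
Conditions: 20 (excess), CH2Cl2, hν (Hg lamp, Pyrex), −78 °C; then neutral Al2O3
Reagents that add atoms: none
Why: Enone–allene [2+2] photocycloaddition, which normally places the allene central carbon on the enone α-carbon. Ring B is already trans-fused to ring A, so closure of the biradical to the less strained cis B/C array (C15 on the face of 9β-H) should be preferred, the α face also being flanked by the lactone bridge; alumina converges any trans-fused cyclobutane through the C14 enol.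

Step 15
Reactants: 21 photoadduct
Product: 22 12α-hydroxy ketone
Conditions: KHMDS, THF, −78 °C; 2-(phenylsulfonyl)-3-phenyloxaziridine; AcOH
Reagents that add atoms: 2-(phenylsulfonyl)-3-phenyloxaziridine, O=S(=O)(c1ccccc1)N1OC1c1ccccc1
Why: Davis enolate oxidation; kinetic deprotonation takes the unhindered C12 methylene rather than the tertiary C14–H or the ester C6–H. The oxidant approaches anti to the cyclobutane carbon C16 that leans over the β face. The resulting 12α-oxygen is also equatorial in the preferred half-chair, so kinetic and thermodynamic preferences agree.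

Step 16
Reactants: 22 12α-hydroxy ketone
Product: 23 methylenecyclobutane ketone, 3,12-bis-TBS ether, C7 methyl ester
Conditions: TBSOTf, 2,6-lutidine, CH2Cl2, 0 °C
Reagents that add atoms: tert-butyldimethylsilyl trifluoromethanesulfonate, CC(C)(C)[Si](C)(C)OS(=O)(=O)C(F)(F)F
Why: Silylation under weakly basic conditions leaves C12 and C14 untouched and turns O12 into a poor leaving group for the next step.

Step 17
Reactants: 23 methylenecyclobutane ketone
Product: 24 13-hydroxy-16-methylene pentacycle, 3,12-bis-TBS ether, C7 methyl ester
Conditions: SmI2 (slow addition), HMPA, t-BuOH, THF, 0 °C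
Reagents that add atoms: none
Why: Electron transfer to the C13 carbonyl gives a samarium ketyl whose carbon adds 3-exo-trig to C16 of the neighbouring exocyclic alkene, producing a cyclopropylcarbinyl radical centred on C17. β-Scission of the cyclopropane bond C14–C16, which is also a cyclobutane bond, restores C16=C17, leaves a secondary C14 radical and releases the four-ring strain, so the net 1,2-vinyl shift is irreversible; a second electron and t-BuOH (or hydrogen abstraction from THF) turn C14 into CH2. The closest known reaction type is the SmI2-induced rearrangement of enone–allene photoadducts (2-methylenecyclobutyl ketones) to bridgehead-hydroxy methylenebicyclo[3.2.1]octanes, a Dowd–Beckwith-type shift. Ring D (C8–C14–C13–C16–C15) is therefore closed by a 3-exo-trig addition followed by ring-expanding fragmentation, not by a direct five-membered closure. The only new stereocentre, C13, is fixed by geometry: C16 hangs from C14 on the β face and can reach only the β lobe of C13, which leaves O13 pointing outward. The unimolecular shift must outrun a second reduction of the ketyl, which would expel O12 or give the secondary carbinol; slow addition keeps the Sm(II) concentration low, silyloxide is a poor leaving group, and the equatorial C12–O bond lies near the nodal plane of the ketyl π system whereas the C14–C16 bond is nearly parallel to it. The ring-fusion bond C8–C14 is equally poorly aligned, so cyclobutylcarbinyl opening to an eight-membered ring should not compete.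

Step 18
Reactants: 24 13-hydroxy-16-methylene pentacycle
Product: 25 3,12-bis-TBS ether of the target acid
Conditions: n-PrSH, n-BuLi, HMPA, 0 °C → rt; then dil. HCl
Reagents that add atoms: none
Why: SN2 demethylation by thiolate attacks the ester methyl, not the hindered acyl carbon. The lactone oxygen sits on tertiary C10 and cannot be displaced, and with O3 silylated no retro-aldol can start.

Step 19
Reactants: 25 bis-silyl acid
Product: 26 target, CNP0260503.1
Conditions: HF·pyridine, pyridine, THF, 0 °C → rt
Reagents that add atoms: none
Why: Fluoride-driven desilylation in a buffered, weakly acidic medium avoids both base-induced C3 epimerisation and acid-induced rearrangement of the 13-hydroxy-16-ene.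

## Compound list

1 | 2-methylcyclohexane-1,3-dione | CC1C(=O)CCCC1=O | starting material
2 | methyl vinyl ketone | C=CC(C)=O | starting material
3 | 2-methyl-2-(3-oxobutyl)cyclohexane-1,3-dione | CC(=O)CCC1(C)C(=O)CCCC1=O | intermediate
4 | (S)-Wieland–Miescher ketone | C[C@]12CCC(=O)C=C1CCCC2=O | intermediate
5 | (4aS,5S)-5-hydroxy-4a-methyl-4,4a,5,6,7,8-hexahydronaphthalen-2(3H)-one | C[C@]12CCC(=O)C=C1CCC[C@@H]2O | intermediate
6 | TBS ether of 5 | C[C@]12CCC(=O)C=C1CCC[C@@H]2O[Si](C)(C)C(C)(C)C | intermediate
7 | cross-conjugated dienone | C[C@]12C=CC(=O)C=C1CCC[C@@H]2O[Si](C)(C)C(C)(C)C | intermediate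
8 | ring-A aldehyde acid (Z-enoic acid, 4α-CHO) | OC(=O)/C=C1/CCC[C@H](O[Si](C)(C)C(C)(C)C)[C@@]1(C)C=O | intermediate
9 | ring-A diacid | OC(=O)/C=C1/CCC[C@H](O[Si](C)(C)C(C)(C)C)[C@@]1(C)C(=O)O | intermediate
10 | ring-A dimethyl ester (Z-enoate) | COC(=O)/C=C1/CCC[C@H](O[Si](C)(C)C(C)(C)C)[C@@]1(C)C(=O)OC | intermediate
11 | β,γ-unsaturated diester (C5=C10) | COC(=O)CC1=CCC[C@H](O[Si](C)(C)C(C)(C)C)[C@@]1(C)C(=O)OC | intermediate
12 | 5α,10α-epoxide | COC(=O)C[C@]12O[C@H]1CC[C@H](O[Si](C)(C)C(C)(C)C)[C@@]2(C)C(=O)OC | intermediate
13 | keto diester (C10 ketone, 5β-H) | COC(=O)C[C@H]1C(=O)CC[C@H](O[Si](C)(C)C(C)(C)C)[C@@]1(C)C(=O)OC | intermediate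
14 | 3-ethoxycyclohex-2-en-1-one | CCOC1=CC(=O)CCC1 | starting material
15 | lithium aldolate | CCOC1=CC(=O)[C@@H](CC1)[C@]2([O-])CC[C@H](O[Si](C)(C)C(C)(C)C)[C@@](C)(C(=O)OC)[C@H]2CC(=O)OC.[Li+] | intermediate
16 | C10 TMS ether of the aldol adduct | CCOC1=CC(=O)[C@@H](CC1)[C@]2(O[Si](C)(C)C)CC[C@H](O[Si](C)(C)C(C)(C)C)[C@@](C)(C(=O)OC)[C@H]2CC(=O)OC | intermediate
17 | lithium C8-alkoxide (ring B closed; C6 and C8 not defined, both are erased or equilibrated) | CCOC1=CC2([O-])C(C(=O)OC)[C@@H]3[C@](C)(C(=O)OC)[C@@H](O[Si](C)(C)C(C)(C)C)CC[C@@]3(O[Si](C)(C)C)[C@@H]2CC1.[Li+] | intermediate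
18 | hydroxy enone diester | O=C1C=C2[C@@H](C(=O)OC)[C@@H]3[C@](C)(C(=O)OC)[C@@H](O[Si](C)(C)C(C)(C)C)CC[C@@]3(O)[C@@H]2CC1 | intermediate
19 | A/B/C lactone enone | O=C1C=C2[C@@H](C(=O)OC)[C@@H]3[C@@]4(C)[C@@H](O[Si](C)(C)C(C)(C)C)CC[C@@]3(OC4=O)[C@@H]2CC1 | intermediate
20 | propadiene (allene) | C=C=C | starting material
21 | allene photoadduct (C13 ketone, C12 unsubstituted) | C=C1C[C@]23[C@H]1C(=O)CC[C@H]2[C@@]12CC[C@H](O[Si](C)(C)C(C)(C)C)[C@@](C)(C(=O)O1)[C@H]2[C@@H]3C(=O)OC | intermediate
22 | 12α-hydroxy ketone | C=C1C[C@]23[C@H]1C(=O)[C@@H](O)C[C@H]2[C@@]12CC[C@H](O[Si](C)(C)C(C)(C)C)[C@@](C)(C(=O)O1)[C@H]2[C@@H]3C(=O)OC | intermediate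
23 | methylenecyclobutane ketone, 3,12-bis-TBS ether | C=C1C[C@]23[C@H]1C(=O)[C@@H](O[Si](C)(C)C(C)(C)C)C[C@H]2[C@@]12CC[C@H](O[Si](C)(C)C(C)(C)C)[C@@](C)(C(=O)O1)[C@H]2[C@@H]3C(=O)OC | intermediate
24 | 13-hydroxy-16-methylene pentacycle, 3,12-bis-TBS ether, methyl ester | C=C1C[C@]23C[C@@]1(O)[C@@H](O[Si](C)(C)C(C)(C)C)C[C@H]2[C@@]12CC[C@H](O[Si](C)(C)C(C)(C)C)[C@@](C)(C(=O)O1)[C@H]2[C@@H]3C(=O)OC | intermediate
25 | 3,12-bis-TBS ether of the target acid | C=C1C[C@]23C[C@@]1(O)[C@@H](O[Si](C)(C)C(C)(C)C)C[C@H]2[C@@]12CC[C@H](O[Si](C)(C)C(C)(C)C)[C@@](C)(C(=O)O1)[C@H]2[C@@H]3C(=O)O | intermediate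
26 | CNP0260503.1 | C=C1C[C@]23C[C@@]1(O)[C@@H](O)C[C@H]2[C@@]12CC[C@H](O)[C@@](C)(C(=O)O1)[C@H]2[C@@H]3C(=O)O | target

## Step count and least certain steps

Total step count: 19. Longest linear sequence: 19 steps (1 → 26); 2, 14 and 20 enter as purchased materials.

**Step 17 (key step).**
- *Most likely failure:* A second electron reaches the ketyl before the vinyl shift. The result is reductive loss of the 12-oxygen or plain reduction of the ketone, because samarium(III) both activates O12 and supplies a carbanion at C13.
- *Fallback:* Generate the ketyl as a neutral radical.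
  - From 23, slow addition of Bu3SnH with AIBN in refluxing benzene puts a stannyl radical on the carbonyl oxygen.
  - The same 3-exo addition and fragmentation follow, and the C14 radical takes hydrogen from the stannane. This gives the 13-O-tributylstannyl ether F1.
  - F1 is hydrolysed on moist silica or with aqueous KF and returns to the route at 24.
  - No anion is ever formed next to O12, so expulsion of silyloxide has no pathway.

**Step 11.**
- *Most likely failure:* The C5 cation may be quenched otherwise than by hydride shift. Possible paths are migration of C1 (ring contraction), loss of a C6 proton toward the conjugated ester, or loss of the silyl ether to the Lewis acid.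
- *Fallback:* Deliver 5β-H by hydroxyl-directed hydrogenation instead of migration.
  - From 10, allylic oxidation of C10 (CrO3·3,5-dimethylpyrazole) gives the γ-oxo enoate F2.
  - HF·pyridine frees the axial 3β-hydroxyl in hydroxy γ-oxo enoate F3.
  - Crabtree's catalyst under H2, anchored on that hydroxyl, adds hydrogen to the β face of C5=C6 and gives hydroxy keto diester F4.
  - TBSOTf/2,6-lutidine returns to the route at 13.

**Step 12.**
- *Most likely failure:* Proton transfer between the basic enolate and the ketone instead of addition; reversal of the aldol on warming; acylation of the new alkoxide by the nearby C7 ester before silicon arrives; or poor simple diastereoselection at C9.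
- *Fallback:* Use a far less basic metal enolate and separate the protection step.
  - From 14, kinetic enolate bromination (LDA, then NBS) gives 6-bromo-3-ethoxycyclohex-2-en-1-one F5.
  - Activated zinc in THF converts F5 into a Reformatsky enolate that adds to 13.
  - A cold acidic quench gives the free C10 carbinol F6.
  - Silylation with TMSOTf/2,6-lutidine rejoins the route at 16.

**Step 13.**
- *Most likely failure:* Deprotonation at C12 or C9 instead of C6; an unfavourable equilibrium for the addition to the poorly electrophilic vinylogous ester; or, in the acid phase, dehydration of the C10 carbinol competing with lactonisation.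
- *Fallback:* Create the C6 enolate by reduction, not by deprotonation.
  - From 16, LiHMDS with TMSCl present, then NBS, gives the α-bromo ester F7.
  - SmI2 at −78 °C produces the samarium(III) enolate only at C6. Samarium also activates the C8 carbonyl, so the ring closes.
  - The same acid treatment leads back to the route at 19.

**Step 14.**
- *Most likely failure:* Poor facial selectivity. The 6β-ester sits next to the face that must be attacked, and the tied-back lactone shields the α face only moderately. A share of head-to-tail addition is also possible.
- *Fallback:* Irradiate before the lactone is closed, when the α face carries a bulky axial silyl ether and a freely rotating ester.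
  - From 16, ring closure as in step 13 to 17 is followed by a mild work-up (wet silica or oxalic acid). This unmasks the enone but leaves the tertiary silyl ether, giving the 10-OTMS enone diester F8.
  - Irradiation of F8 with 20 gives the 10-OTMS photoadduct F9.
  - Dilute HCl removes silicon and lets the lactone form, rejoining the route at 21.

**Step 15.**
- *Most likely failure:* Enolisation toward the allylic C14–H, or attack of the oxidant on the β face.
- *Fallback:* Pass through an isolable enol ether and oxidise it with a neutral reagent.
  - From 21, LDA then TBSOTf gives the C12=C13 TBS enol ether F10, which can be freed of any regioisomer.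
  - Dimethyldioxirane at −78 °C epoxidises the electron-rich enol ether in preference to the exocyclic methylene.
  - Rubottom silyl migration gives the α-silyloxy ketone directly and rejoins the route at 23. A minor 12β epimer could be equilibrated to the equatorial 12α isomer.

## Further compounds

F1 | step 17 | 13-O-tributylstannyl ether of 24 | C=C1C[C@]23C[C@@]1(O[Sn](CCCC)(CCCC)CCCC)[C@@H](O[Si](C)(C)C(C)(C)C)C[C@H]2[C@@]12CC[C@H](O[Si](C)(C)C(C)(C)C)[C@@](C)(C(=O)O1)[C@H]2[C@@H]3C(=O)OC
F2 | step 11 | γ-oxo enoate (C10 ketone, E-enoate, 3β-OTBS) | COC(=O)/C=C1/C(=O)CC[C@H](O[Si](C)(C)C(C)(C)C)[C@@]1(C)C(=O)OC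
F3 | step 11 | hydroxy γ-oxo enoate (3β-OH) | COC(=O)/C=C1/C(=O)CC[C@H](O)[C@@]1(C)C(=O)OC
F4 | step 11 | hydroxy keto diester (5β-H, 3β-OH) | COC(=O)C[C@H]1C(=O)CC[C@H](O)[C@@]1(C)C(=O)OC
F5 | step 12 | 6-bromo-3-ethoxycyclohex-2-en-1-one (racemic) | CCOC1=CC(=O)C(Br)CC1
F6 | step 12 | free C10 carbinol of the aldol adduct | CCOC1=CC(=O)[C@@H](CC1)[C@]2(O)CC[C@H](O[Si](C)(C)C(C)(C)C)[C@@](C)(C(=O)OC)[C@H]2CC(=O)OC
F7 | step 13 | α-bromo ester of 16 (C6 not defined) | CCOC1=CC(=O)[C@@H](CC1)[C@]2(O[Si](C)(C)C)CC[C@H](O[Si](C)(C)C(C)(C)C)[C@@](C)(C(=O)OC)[C@H]2C(Br)C(=O)OC
F8 | step 14 | 10-OTMS enone diester | O=C1C=C2[C@@H](C(=O)OC)[C@@H]3[C@](C)(C(=O)OC)[C@@H](O[Si](C)(C)C(C)(C)C)CC[C@@]3(O[Si](C)(C)C)[C@@H]2CC1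
F9 | step 14 | 10-OTMS photoadduct | C=C1C[C@]23[C@H]1C(=O)CC[C@H]2[C@]1(O[Si](C)(C)C)CC[C@H](O[Si](C)(C)C(C)(C)C)[C@@](C)(C(=O)OC)[C@H]1[C@@H]3C(=O)OC
F10 | step 15 | C12=C13 TBS enol ether of 21 | C=C1C[C@]23[C@H]1C(O[Si](C)(C)C(C)(C)C)=CC[C@H]2[C@@]12CC[C@H](O[Si](C)(C)C(C)(C)C)[C@@](C)(C(=O)O1)[C@H]2[C@@H]3C(=O)OC
A1 | alternative 1 | cis-hydrindanone with C10 ketone, 13-TBS enol ether, 12-benzyloxy group and 8-propargyl arm | C#CC[C@]12C=C(O[Si](C)(C)C(C)(C)C)[C@@H](OCc3ccccc3)C[C@H]1C(=O)CC2
A2 | alternative 2 | C3–O–C10 oxygen-bridged pentacyclic diester with 12,13-acetonide and C1=C2 alkene | C=C1C[C@]23C[C@@]1(OC(C)(C)O4)[C@@H]4C[C@H]2[C@@]12C=C[C@@H](O1)[C@@](C)(C(=O)OC)[C@H]2[C@@H]3C(=O)OC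
A3 | alternative 3 | cis-hydrindenedione with C10 ketone, C12 enone and 8-propargyl arm | C#CC[C@]12C=CC(=O)C[C@H]1C(=O)CC2
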